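I began with an easy step: Q minus G over their sum is the excess asked for, and the earlier runs give it at each reading.

| flask | E | D | Z | temperature | remark | time |
|---|---|---|---|---|---|---|
| zeta | 0.010 M | 0.010 M | 0.044 M | −5 °C | run made earlier |  |
| epsilon | 0.015 M | 0.015 M | 0.044 M | 30 °C | run made earlier |  |
| spring | 0.020 M | 0.020 M | 0.0440 M | 30 °C |  | 30 min |
| noon | 0.020 M | 0.020 M | 0.0440 M | 0 °C |  | 30 min |
| autumn | 0.020 M | 0.020 M | 0.0440 M | 60 °C |  | 30 min |

- zeta (time / min: Q / %, G / %): 15.0: 9, 5; 30.0: 15, 1; 50.0: 21, 4; 60.0: 17, 8; 120: 29, 17; 240: 38, 30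
- epsilon (time / min: Q / %, G / %): 2.50: 6, 5; 8.00: 14, 11; 12.0: 22, 20; 20.0: 27, 27; 30.0: 33, 33; 40.0: 36, 37

(standard deviation of a reading: 1.5 percentage points)

- Z is single-handed; E and D are mirror images of each other, charged as a racemate, each of them at the stated concentration
- an excess is the difference of the two amounts in percent of their sum
- an excess is below zero if the other one leads
- the handed part of Z does not stay in what it makes, so the products of the two hands are mirror images too

1. the flask with the highest excess of Q over G ("all alike" if they lie within 1.5 percentage points) (spring / noon / autumn / all alike)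
2. excess of Q over G at the end, spring
3. excess of Q over G at the end, noon
4. excess of Q over G at the end, autumn

I kept the books on E and D together, the limiting reagent by the charge in the new flasks, where their 0.0400 M stands below the 0.0440 M of Z. In the zeta run at −5 °C, the entries at 30.0 min were Q 15% and G 1%. At 240 min they were Q 38%, G 30% and 32.0% not among the products, so the excess read 11.8%. From 30.0 min on the excess read lower at each reading, so I counted its half-lives from an assumed start of pure Q. The half-life of the excess, the time in which an excess shrinks by a factor 2, read 77.7 min in the zeta run.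

The epsilon run at 30 °C read 9.09% at 2.50 min, which gives a half-life of 0.723 min. That reading is poor: Q and G differ by 1 percentage point against a scatter of 1.5 points. But noon lies 14.3% of the way from zeta to epsilon, so that reading enters my reckoning for noon with that weight. Taking the logarithm of the half-life as straight in temperature, I got 39.8 min at 0 °C. So 30 min at noon is 0.753 half-lives, and I expected an excess near 59.3%. Spring has 41.5 half-lives, so I expected it near zero, and autumn, hotter still, near zero too.

The forecast reasoned “The products are mirror images, so this is a kinetic resolution” and gave 1% for spring, 22% for noon and −4.5% for autumn, with noon highest. Its noon value stood below my 59.3%.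

The flasks gave 0.650% for spring, 52.3% for noon and 0.00831% for autumn, with noon highest.

    E ⇌ L (K = 0.0780, k = 0.400 min⁻¹, Ea = 75.0 kJ mol⁻¹, ΔH = −62.0 kJ mol⁻¹)
    Q ⇌ G (k = 0.0210 min⁻¹, Ea = 89.0 kJ mol⁻¹)
    Z ⇌ J (K = 0.270, k = 0.0200 min⁻¹, Ea = 78.0 kJ mol⁻¹, ΔH = −6.00 kJ mol⁻¹)
    Z + D → G (k = 0.00330 M⁻¹ min⁻¹, Ea = 53.0 kJ mol⁻¹)
    L → X (k = 0.00250 min⁻¹, Ea = 87.0 kJ mol⁻¹)
    Z + E → Q (k = 0.500 M⁻¹ min⁻¹, Ea = 40.0 kJ mol⁻¹)
    D ⇌ L (K = 0.0780, k = 0.400 min⁻¹, Ea = 75.0 kJ mol⁻¹, ΔH = −62.0 kJ mol⁻¹)
    (constants at 0 °C)

In these equations Q and G turn into each other, and noon stood at Q 16.2% and G 5.07% after 30.0 min. The excess of noon counts as 0.935 half-lives against my 0.753. The neighbour is spring run at 55 °C. Extrapolating from 77.7 min in the same way gave a half-life of 0.0256 min, so 30 min is 1172 half-lives, and that flask gave 0.0168%.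

The earlier runs and the new flask stem from a simulated flask with constants of no real substance.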